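The cyclohexane ring is numbered C1 (carbinol), C2 (CHBr), C3, C4 (side-chain carbon), C5, C6. It is cut at C1–C2 and C5–C6 into a C2–C5 diene and a C6=C1 dienophile. One enantioselective endo Diels–Alder reaction of an acyclic (E)-1-bromo-3-(silyloxymethyl)butadiene with methacrolein closes the ring and sets C1 and C2. It exploits the 1,2,4-pattern of the ring (bromine ortho, side chain para to quaternary C1) and the cis C1–O/C2–Br relation, which alkene bromohydration cannot deliver. The formyl group is an oxygen surrogate, exchanged with retention. C4 follows by radical hydrogenation, and the dienol chain comes from (S)-linalool by Heck coupling.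

Key step: step 4

Remark: (S)-(+)-linalool (coriandrol) is assumed to be purchasable in high enantiomeric purity.
Remark: the (R)-oxazaborolidinium salt is assumed to expose the enal face that leads to (1S,2S)-6; if the sense is opposite, the equally available (S)-enantiomer is used.
Remark: the ring numbering C1–C6 defined above is used throughout.

Step 1
Reactants: 1 2-methylidenepropane-1,3-diol
Product: 2 2-({[tert-butyl(dimethyl)silyl]oxy}methyl)prop-2-en-1-ol
Conditions: NaH (1.0 equiv), THF, 0 °C; TBSCl (1.0 equiv), rt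
Reagents that add atoms: tert-butyldimethylsilyl chloride (TBSCl), CC(C)(C)[Si](C)(C)Cl
Why: O-silylation of the sparingly soluble monosodium alkoxide favours monoprotection of the symmetrical diol, and no stereocentre is involved.

Step 2
Reactants: 2 2-({[tert-butyl(dimethyl)silyl]oxy}methyl)prop-2-en-1-ol
Product: 3 2-({[tert-butyl(dimethyl)silyl]oxy}methyl)prop-2-enal
Conditions: MnO2 (excess), CH2Cl2, rt
Reagents that add atoms: none
Why: Allylic alcohol oxidation on MnO2 stops at the enal and leaves the silyl ether untouched.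

Step 3
Reactants: 3 2-({[tert-butyl(dimethyl)silyl]oxy}methyl)prop-2-enal
Product: 4 {[(3E)-4-bromo-2-methylidenebut-3-en-1-yl]oxy}(tert-butyl)dimethylsilane
Conditions: CHBr3, CrBr2, THF, 0 °C to rt
Reagents that add atoms: bromoform, BrC(Br)Br
Why: In the Takai–Utimoto haloolefination the geminal dichromium species formed from CHBr3 and divalent chromium adds 1,2 to the enal and eliminates to give the (E)-bromoalkene, which is the geometry the cycloaddition needs.

Step 4
Reactants: 4 {[(3E)-4-bromo-2-methylidenebut-3-en-1-yl]oxy}(tert-butyl)dimethylsilane; 5 methacrolein (2-methylprop-2-enal)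
Product: 6 (1S,2S)-2-bromo-4-({[tert-butyl(dimethyl)silyl]oxy}methyl)-1-methylcyclohex-3-ene-1-carbaldehyde (Br and CHO cis)
Conditions: (R)-tetrahydro-1-(2-methylphenyl)-3,3-diphenyl-1H,3H-pyrrolo[1,2-c][1,3,2]oxazaborole (20 mol %), HN(SO2CF3)2 (20 mol %), CH2Cl2, −78 to −40 °C
Reagents that add atoms: none
Why: The step is a concerted, asynchronous [4π+2π] cycloaddition of s-cis 4 with boron-coordinated s-trans methacrolein, in which the C5–C6 bond (free diene terminus to enal β-carbon) runs ahead of the C1–C2 bond. The closest known reaction type is the oxazaborolidinium-catalysed enantioselective Diels–Alder reaction of α-substituted acroleins with acyclic 1- and 2-substituted dienes. The single six-membered carbocycle is closed in an intermolecular [4+2] mode, suprafacial on both partners. The relative configuration C1/C2 follows from the (E)-bromoalkene geometry together with the endo position of the formyl group, which places Br cis to CHO, and the absolute configuration follows from the catalyst, which binds the enal through B–O coordination and a formyl C–H···O contact and shields one face. The step needs ortho/para regioselectivity, secured because the lone-pair donor bromine at C2 and the alkyl group at C4 both enlarge the HOMO coefficient at C5, which meets the β-carbon C6, and it needs no periselectivity because 4 holds only one diene. The electron-withdrawing silyloxymethyl and formyl groups should disfavour ionisation of the allylic C–Br bond of 6 under the Lewis acid.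

Step 5
Reactants: 6 (1S,2S)-2-bromo-4-({[tert-butyl(dimethyl)silyl]oxy}methyl)-1-methylcyclohex-3-ene-1-carbaldehyde
Product: 7 (1S,2S,4S)-2-bromo-4-({[tert-butyl(dimethyl)silyl]oxy}methyl)-1-methylcyclohexane-1-carbaldehyde (all-cis CHO/Br/CH2OTBS)
Conditions: Mn(dpm)3 [tris(2,2,6,6-tetramethylheptane-3,5-dionato)manganese] (10 mol %), PhSiH3, t-BuOOH, i-PrOH, rt
Reagents that add atoms: none
Why: In this metal-hydride hydrogen-atom-transfer hydrogenation the manganese hydride gives H• to the less substituted C3, so the tertiary radical sits at C4 and never β to bromine, and the second hydrogen should arrive axially in the chair with equatorial CH3 and Br, which makes CH2OTBS equatorial and sets C4 as S.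

Step 6
Reactants: 7 (1S,2S,4S)-2-bromo-4-({[tert-butyl(dimethyl)silyl]oxy}methyl)-1-methylcyclohexane-1-carbaldehyde
Product: 9 (1R,2S,4S)-2-bromo-4-(hydroxymethyl)-1-methylcyclohexan-1-ol, via tertiary formate 8 (not isolated)
Conditions: mCPBA, CH2Cl2, 0 °C to rt; then HCl (1.25 M in MeOH), 0 °C to rt
Reagents that add atoms: 3-chloroperoxybenzoic acid (mCPBA), OOC(=O)c1cccc(Cl)c1
Why: In the Baeyer–Villiger oxidation of this α-quaternary aldehyde the tertiary C1 migrates to oxygen in the Criegee intermediate with retention, so C1–O ends cis to C2–Br, and acidic methanolysis then removes the formyl and silyl groups without touching the bromohydrin.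

Step 7
Reactants: 9 (1R,2S,4S)-2-bromo-4-(hydroxymethyl)-1-methylcyclohexan-1-ol
Product: 10 (1S,3S,4R)-3-bromo-4-hydroxy-4-methylcyclohexane-1-carbaldehyde
Conditions: 2,2,6,6-tetramethylpiperidin-1-oxyl (TEMPO, 10 mol %), PhI(OAc)2, CH2Cl2, rt
Reagents that add atoms: none
Why: The oxoammonium (TEMPO) oxidation takes only the primary alcohol to the aldehyde, while the tertiary alcohol cannot be oxidised and the secondary bromide is inert.

Step 8
Reactants: 10 (1S,3S,4R)-3-bromo-4-hydroxy-4-methylcyclohexane-1-carbaldehyde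
Product: 11 (1R,2S,4S)-2-bromo-4-ethynyl-1-methylcyclohexan-1-ol
Conditions: dimethyl (1-diazo-2-oxopropyl)phosphonate, K2CO3, MeOH, 0 °C to rt
Reagents that add atoms: dimethyl (1-diazo-2-oxopropyl)phosphonate, COP(=O)(OC)C(=[N+]=[N-])C(C)=O
Why: In the Ohira–Bestmann form of the Seyferth–Gilbert homologation the mild carbonate medium can only drive the α-centre C4 towards its equatorial (desired) configuration, and the cis-bromohydrin cannot close to an epoxide because O and Br cannot become antiperiplanar.

Step 9
Reactants: 11 (1R,2S,4S)-2-bromo-4-ethynyl-1-methylcyclohexan-1-ol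
Product: 13 (1R,2S,4S)-2-bromo-4-[(1E)-1-iodoprop-1-en-2-yl]-1-methylcyclohexan-1-ol, via alkenylalane 12 (not isolated)
Conditions: AlMe3 (3 equiv), Cp2ZrCl2 (20 mol %), CH2Cl2, 0 °C to rt; then I2, THF, −30 °C
Reagents that add atoms: trimethylaluminium, C[Al](C)C; iodine, II
Why: The zirconium-catalysed Negishi carboalumination adds CH3 and Al syn across the terminal alkyne with Al at the terminus, and iodinolysis proceeds with retention, which fixes the (E)-trisubstituted alkene while the hydroxyl is masked in situ as its aluminium alkoxide.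

Step 10
Reactants: 13 (1R,2S,4S)-2-bromo-4-[(1E)-1-iodoprop-1-en-2-yl]-1-methylcyclohexan-1-ol; 14 (S)-linalool [(3S)-3,7-dimethylocta-1,6-dien-3-ol]
Product: 15 (1R,2S,4S)-2-bromo-4-[(2E,4E,6S)-6-hydroxy-6,10-dimethylundeca-2,4,9-trien-2-yl]-1-methylcyclohexan-1-ol (target)
Conditions: Pd(OAc)2 (10 mol %), n-Bu4NCl, NaHCO3, DMF, 40 °C
Reagents that add atoms: none
Why: In the Heck reaction zerovalent palladium inserts into the C–I bond with retention, adds syn to the terminus of the monosubstituted vinyl group of 14, and can eliminate β-hydride only towards the new bond because the carbinol carbon carries no hydrogen, which gives the (E,E)-diene while the secondary bromide, the trisubstituted alkene and both tertiary alcohols stay untouched and the side-chain stereocentre comes unchanged from 14.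

Compound list
1 | 2-methylidenepropane-1,3-diol | C=C(CO)CO | starting material
2 | 2-({[tert-butyl(dimethyl)silyl]oxy}methyl)prop-2-en-1-ol | C=C(CO)CO[Si](C)(C)C(C)(C)C | intermediate
3 | 2-({[tert-butyl(dimethyl)silyl]oxy}methyl)prop-2-enal | C=C(C=O)CO[Si](C)(C)C(C)(C)C | intermediate
4 | {[(3E)-4-bromo-2-methylidenebut-3-en-1-yl]oxy}(tert-butyl)dimethylsilane | Br/C=C/C(=C)CO[Si](C)(C)C(C)(C)C | intermediate
5 | methacrolein (2-methylprop-2-enal) | C=C(C)C=O | starting material
6 | (1S,2S)-2-bromo-4-({[tert-butyl(dimethyl)silyl]oxy}methyl)-1-methylcyclohex-3-ene-1-carbaldehyde | CC(C)(C)[Si](C)(C)OCC=1CC[C@@](C)(C=O)[C@@H](Br)C=1 | intermediate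
7 | (1S,2S,4S)-2-bromo-4-({[tert-butyl(dimethyl)silyl]oxy}methyl)-1-methylcyclohexane-1-carbaldehyde | CC(C)(C)[Si](C)(C)OC[C@H]1CC[C@@](C)(C=O)[C@@H](Br)C1 | intermediate
8 | (1R,2S,4S)-2-bromo-4-({[tert-butyl(dimethyl)silyl]oxy}methyl)-1-methylcyclohexyl formate | CC(C)(C)[Si](C)(C)OC[C@H]1CC[C@@](C)(OC=O)[C@@H](Br)C1 | intermediate
9 | (1R,2S,4S)-2-bromo-4-(hydroxymethyl)-1-methylcyclohexan-1-ol | OC[C@H]1CC[C@@](C)(O)[C@@H](Br)C1 | intermediate
10 | (1S,3S,4R)-3-bromo-4-hydroxy-4-methylcyclohexane-1-carbaldehyde | O=C[C@H]1CC[C@@](C)(O)[C@@H](Br)C1 | intermediate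
11 | (1R,2S,4S)-2-bromo-4-ethynyl-1-methylcyclohexan-1-ol | C#C[C@H]1CC[C@@](C)(O)[C@@H](Br)C1 | intermediate
12 | (E)-alkenyl(dimethyl)alane of 11, with the hydroxyl as its dimethylaluminium alkoxide | C[Al](C)/C=C(\C)[C@H]1CC[C@@](C)(O[Al](C)C)[C@@H](Br)C1 | intermediate
13 | (1R,2S,4S)-2-bromo-4-[(1E)-1-iodoprop-1-en-2-yl]-1-methylcyclohexan-1-ol | I/C=C(\C)[C@H]1CC[C@@](C)(O)[C@@H](Br)C1 | intermediate
14 | (S)-linalool, (3S)-3,7-dimethylocta-1,6-dien-3-ol | CC(C)=CCC[C@](C)(O)C=C | starting material
15 | (1R,2S,4S)-2-bromo-4-[(2E,4E,6S)-6-hydroxy-6,10-dimethylundeca-2,4,9-trien-2-yl]-1-methylcyclohexan-1-ol | CC(C)=CCC[C@](C)(O)/C=C/C=C(\C)[C@H]1CC[C@@](C)(O)[C@@H](Br)C1 | target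

Total step count: 10. Longest linear sequence: 10 steps (1 to 15); 5 and 14 are bought.

Steps most likely to fail

**Step 4.**
- What may go wrong: bromine lowers the diene HOMO, so the cycloaddition may be slow. The strong cationic Lewis acid may ionise the allylic C–Br bond of the adduct. Endo and facial control may erode.
- Fallback (sets out from 4 and 5, comes back at 9): stereocontrol is moved from catalysis to resolution. 4 and 5 are combined without a chiral catalyst (MeAlCl2, CH2Cl2, −78 °C, or heating in toluene). The racemic endo adduct is carried through steps 5 and 6. Racemic 9 is then acylated at the primary hydroxyl by a lipase (Burkholderia cepacia lipase, vinyl acetate, t-BuOMe). [(1S,3S,4R)-3-bromo-4-hydroxy-4-methylcyclohexyl]methyl acetate F1 is separated from the unreacted antipode (1S,2R,4R)-2-bromo-4-(hydroxymethyl)-1-methylcyclohexan-1-ol F2, and K2CO3 in MeOH returns 9. If the enzyme prefers the antipode, 9 is the alcohol left behind.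

**Step 5.**
- What may go wrong: bromine may be lost by halogen abstraction or elimination from radical intermediates. The formyl group may be attacked (reduction or decarbonylation). Facial selectivity at C4 may be poor.
- Fallback (sets out from 6, comes back at 11): the C3=C4 bond is reduced as a polarised enal by ionic hydride transfer instead of as an isolated alkene.
  - HF·pyridine in THF frees (1S,2S)-2-bromo-4-(hydroxymethyl)-1-methylcyclohex-3-ene-1-carbaldehyde F3.
  - MnO2 oxidises only the allylic alcohol to (3S,4S)-3-bromo-4-methylcyclohex-1-ene-1,4-dicarbaldehyde F4.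
  - Organocatalytic transfer hydrogenation (Hantzsch ester, dibenzylammonium trifluoroacetate) activates only the conjugated, unhindered formyl group as its iminium ion. After equilibration of C4 it gives (1S,2S,4S)-2-bromo-1-methylcyclohexane-1,4-dicarbaldehyde F5.
  - One equivalent of the Ohira–Bestmann reagent (K2CO3, MeOH, 0 °C) homologates the secondary formyl group and spares the neopentyl one, giving (1S,2S,4S)-2-bromo-4-ethynyl-1-methylcyclohexane-1-carbaldehyde F6.
  - Baeyer–Villiger oxidation with mCPBA gives (1R,2S,4S)-2-bromo-4-ethynyl-1-methylcyclohexyl formate F7, and K2CO3 in MeOH leads to 11.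

**Step 6.**
- What may go wrong: hydride may migrate instead of C1 in the Criegee intermediate, because the β-bromine lowers the migratory aptitude of C1. The aldehyde would then drain to the carboxylic acid.
- Fallback (sets out from 7, comes back at 9): the competing hydrogen is replaced by a methyl group, which migrates far less readily than a tertiary carbon.
  - MeMgBr (THF, −78 °C) gives 1-[(1S,2S,4S)-2-bromo-4-({[tert-butyl(dimethyl)silyl]oxy}methyl)-1-methylcyclohexyl]ethan-1-ol F8 (both carbinol epimers).
  - Dess–Martin periodinane gives 1-[(1S,2S,4S)-2-bromo-4-({[tert-butyl(dimethyl)silyl]oxy}methyl)-1-methylcyclohexyl]ethan-1-one F9.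
  - Trifluoroperacetic acid buffered with Na2HPO4 gives, with retention, (1R,2S,4S)-2-bromo-4-({[tert-butyl(dimethyl)silyl]oxy}methyl)-1-methylcyclohexyl acetate F10.
  - K2CO3 in MeOH frees (1R,2S,4S)-2-bromo-4-({[tert-butyl(dimethyl)silyl]oxy}methyl)-1-methylcyclohexan-1-ol F11, and HCl in MeOH removes the silyl group to give 9.

Further compounds
F1 | step 4 | [(1S,3S,4R)-3-bromo-4-hydroxy-4-methylcyclohexyl]methyl acetate | CC(=O)OC[C@H]1CC[C@@](C)(O)[C@@H](Br)C1
F2 | step 4 | (1S,2R,4R)-2-bromo-4-(hydroxymethyl)-1-methylcyclohexan-1-ol | OC[C@@H]1CC[C@](C)(O)[C@H](Br)C1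
F3 | step 5 | (1S,2S)-2-bromo-4-(hydroxymethyl)-1-methylcyclohex-3-ene-1-carbaldehyde | OCC=1CC[C@@](C)(C=O)[C@@H](Br)C=1
F4 | step 5 | (3S,4S)-3-bromo-4-methylcyclohex-1-ene-1,4-dicarbaldehyde | O=CC=1CC[C@@](C)(C=O)[C@@H](Br)C=1
F5 | step 5 | (1S,2S,4S)-2-bromo-1-methylcyclohexane-1,4-dicarbaldehyde | O=C[C@H]1CC[C@@](C)(C=O)[C@@H](Br)C1
F6 | step 5 | (1S,2S,4S)-2-bromo-4-ethynyl-1-methylcyclohexane-1-carbaldehyde | C#C[C@H]1CC[C@@](C)(C=O)[C@@H](Br)C1
F7 | step 5 | (1R,2S,4S)-2-bromo-4-ethynyl-1-methylcyclohexyl formate | C#C[C@H]1CC[C@@](C)(OC=O)[C@@H](Br)C1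
F8 | step 6 | 1-[(1S,2S,4S)-2-bromo-4-({[tert-butyl(dimethyl)silyl]oxy}methyl)-1-methylcyclohexyl]ethan-1-ol | CC(C)(C)[Si](C)(C)OC[C@H]1CC[C@@](C)(C(C)O)[C@@H](Br)C1
F9 | step 6 | 1-[(1S,2S,4S)-2-bromo-4-({[tert-butyl(dimethyl)silyl]oxy}methyl)-1-methylcyclohexyl]ethan-1-one | CC(C)(C)[Si](C)(C)OC[C@H]1CC[C@@](C)(C(C)=O)[C@@H](Br)C1
F10 | step 6 | (1R,2S,4S)-2-bromo-4-({[tert-butyl(dimethyl)silyl]oxy}methyl)-1-methylcyclohexyl acetate | CC(C)(C)[Si](C)(C)OC[C@H]1CC[C@@](C)(OC(C)=O)[C@@H](Br)C1
F11 | step 6 | (1R,2S,4S)-2-bromo-4-({[tert-butyl(dimethyl)silyl]oxy}methyl)-1-methylcyclohexan-1-ol | CC(C)(C)[Si](C)(C)OC[C@H]1CC[C@@](C)(O)[C@@H](Br)C1
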